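All runs are simulated with constants of no real substance, noise included.

| setting | north-west | north | north-east | west |
|---|---|---|---|---|
| substrate | 120 mM | 120 mM | 240 mM | 550 mM |
| reagent | 360 mM | 180 mM | 360 mM | 360 mM |
| time |  |  |  | 11 min |

- north-west run (time / min: [target] / mM): 0.39: 1.2; 1.2: 4.0; 2.3: 6.2; 3.6: 12.9; 5.2: 17.1; 6.9: 22.4; 8.9: 25.9; 11: 29.0
- north run (time / min: [target] / mM): 0.39: 0.6; 1.2: 1.5; 2.3: 2.9; 3.6: 5.0; 5.2: 8.8; 6.9: 11.3; 8.9: 14.0; 11: 17.8
- north-east run (time / min: [target] / mM): 0.39: 2.8; 1.2: 9.0; 2.3: 20.6; 3.6: 38.2; 5.2: 60.3; 6.9: 78.0; 8.9: 90.6; 11: 96.4

(each reading ± 0.6 mM)

1. how the opening rate goes with [substrate] round the charge of the north-west run: the exponent of the rate at two percent of substrate gone to target (one fixed amount of target, the same in the runs compared)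
2. how the opening rate goes with [reagent] round the charge of the north-west run: the exponent of the rate at two percent of substrate gone to target
3. target in the west run at 11 min, as a share of the substrate charged

- Overall: substrate + reagent -> target.
- Constant volume, constant temperature.
- "The second partner" is reagent.
- An order is taken over about fifteen percent of the charge, up and down.

- The easy step is one division. In the north-east run, the first reading past two percent of the north-west charge is 2.8 mM at 0.39 min, which gives an opening chord from the start of 7.18 mM/min, and the charge of 240 mM over that chord gives 33.4 min; I call this τ, the opening lifetime: the substrate charge divided by the opening chord.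
- My orders come from the same kind of chord, taken in each run from the start to the first reading past that amount of target. The north-west chord is 3.33 mM/min and the north chord is 1.26 mM/min. The north-east run has twice the substrate of the north-west run, and its chord over the north-west chord is 2.16, which gives my substrate order of 1.11. The north run has half the reagent of the north-west run, and its chord over the north-west chord is 0.378, which gives my reagent order of 1.40. Both orders are readings from short chords, so they carry the scatter of the readings.
- First I hold the west run at its opening pace. Scaling the north-west chord by my substrate order gives 18.0 mM/min for the west run, so its τ is 30.6 min, and 11 min counts as 36.0% of its charge.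
- Next I let substrate fall, with reagent treated as held at its charge, the pseudo-first-order count. The share turned is then one minus the exponential of minus the lifetimes elapsed, which gives 30.2% for the west run. In the north-west run, where τ is 36.0 min, the same count gives 31.6 mM against a reading of 29.0 mM at 11 min, a factor of 0.918.
- Last comes the speed-up. The north-east rate reads 13.8 mM/min between 3.6 min and 5.2 min, and the count of 67.3 mM falls short of the 96.4 mM read at 11 min by a factor of 1.43. I carry this larger factor to the west run and get 43.3%, which is below the 65.5% that reagent, the limiting reagent there, allows.
- The forecast gives 1.15 for substrate, 1.3 for reagent and 45% for the west run, and it says “Halving reagent cuts the rate about 2.5-fold”. Its reagent order is lower than my 1.40.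
- The flask gives 1.2 for substrate, 1.0 for reagent and 46.4% for the west run, and the north-run rate read half the north-west rate at equal target.

    substrate ⇌ intermediate, settled at all times (0.2490)
    intermediate + reagent → target (0.3480 /M/min)
    target + reagent → side product (0.5172 /M/min)
    substrate + reagent + target → 2 target (9.180 /M²/min)

- Counted in lifetimes, the west run stands 1.54 times above its count of 30.2%. In the north-east run, the count puts a quarter of the charge at 9.62 min, about twice the 5.12 min at which the flask gets there.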